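## Retrosynthetic overview

1. Azulene numbering is used: C8a is the methylated fusion carbon, C1 and C3 the carbinols, C3a the fusion CH, C4 the ester carbon, C6=C7 the alkene. Late cuts are the aryl ester (Steglich), the C4 carbinol (reduction of the 4-ketone directed by the C3 hydroxyl) and the C6=C7 alkene (1,4-hydrogenation of a C5=C6–C7=C8 dienone, made by Saegusa–Ito oxidation of the C7=C8 cycloadduct).
2. Key disconnection: C5–C6 and C3a–C8a together, by an intramolecular (4+3) cycloaddition of an open-chain epoxy enol silane (oxirane C3–C3a, enol silane C4=C5) onto a tethered (E,E)-diene (C8a=C8–C7=C6).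
3. Enabling feature: the C3(OH)–C3a(H)–C4(O) β-hydroxy-carbonyl triad across the ring fusion. In the seven-membered ring it is flanked by the three-carbon arc C3a–C4–C5 and the four-carbon arc C6–C7–C8–C8a, and C1–C2–C3 of the five-membered ring is the three-atom link. This is the imprint of an oxirane-derived 2-silyloxyallyl cation adding to a diene.
4. The epoxy ketone comes from δ-lactone 11 (anti-selective nucleophilic epoxidation, MeLi opening). Lactone 11 comes from a δ-hydroxy ynoate (syn addition of isopropyl, lactonisation), made by asymmetric propargylation of (2E,4E)-2-methylhexa-2,4-dienal.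
5. Ring order: temporary δ-lactone (step 4, opened in step 6), then the cyclopentane and the cycloheptene together (step 9).

Key step: step 9

Assumption: 4-[(tert-butyldimethylsilyl)oxy]benzoic acid (22) is taken as a purchasable building block, and the silyl-triflate-induced oxirane opening is taken to proceed with inversion at the attacked carbon.

## Route

Step 1
Reactants: 1 (E)-but-2-enal; 2 2-(triphenyl-λ5-phosphanylidene)propanal
Product: 3 (2E,4E)-2-methylhexa-2,4-dienal
Conditions: 1 (excess), toluene, 90 °C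
Reagents that add atoms: none
Why: Wittig olefination with a formyl-stabilised ylide should give the E trisubstituted enal, and the α-branched, doubly conjugated product aldehyde is less reactive than 1, so mono-olefination should prevail.

Step 2
Reactants: 3 (2E,4E)-2-methylhexa-2,4-dienal; 4 allenylboronic acid pinacol ester
Product: 6 (4R,5E,7E)-5-methylnona-5,7-dien-1-yn-4-ol, via pinacol borate ester 5 (not isolated)
Conditions: 3,3'-bis(2,4,6-triisopropylphenyl)-1,1'-binaphthyl-2,2'-diyl hydrogen phosphate (5 mol%, the antipode that gives the 4R alcohol), 4 Å MS, toluene, −20 °C; aqueous work-up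
Reagents that add atoms: none
Why: Brønsted-acid-catalysed propargylboration through a closed six-membered SE2' transition state should add to the Re face of the aldehyde under catalyst control and set the carbinol that becomes C1.

Step 3
Reactants: 6 (4R,5E,7E)-5-methylnona-5,7-dien-1-yn-4-ol
Product: 9 methyl (5R,6E,8E)-5-hydroxy-6-methyldeca-6,8-dien-2-ynoate, via O-trimethylsilyl ether 7 (not isolated), via silylated ynoate 8 (not isolated)
Conditions: n-BuLi (1.0 equiv), THF, −78 °C; Me3SiCl; n-BuLi (1.1 equiv); ClCO2Me; then citric acid, MeOH, 0 °C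
Reagents that add atoms: methyl chloroformate COC(=O)Cl
Why: Transient O-silylation lets the second equivalent of base form the lithium acetylide, which is C-acylated by the chloroformate (acetylide acylation), and mild acid then frees the hydroxyl without touching the stereocentre.

Step 4
Reactants: 9 methyl (5R,6E,8E)-5-hydroxy-6-methyldeca-6,8-dien-2-ynoate
Product: 11 (6R)-6-[(2E,4E)-hexa-2,4-dien-2-yl]-4-(propan-2-yl)-5,6-dihydro-2H-pyran-2-one, via hydroxy trienoate 10 (not isolated)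
Conditions: i-PrMgCl (2.5 equiv), CuBr·SMe2 (10 mol%), THF, −78 → −40 °C; aq NH4Cl, then rt
Reagents that add atoms: isopropylmagnesium chloride CC(C)[Mg]Cl
Why: Copper-catalysed syn conjugate addition of the Grignard reagent to the ynoate places the ester cis to the CH2 chain, the only geometry from which the δ-hydroxyl can lactonise, so the alkene geometry needed later is locked in the ring.

Step 5
Reactants: 11 (6R)-6-[(2E,4E)-hexa-2,4-dien-2-yl]-4-(propan-2-yl)-5,6-dihydro-2H-pyran-2-one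
Product: 12 (1S,4R,6R)-4-[(2E,4E)-hexa-2,4-dien-2-yl]-6-(propan-2-yl)-3,7-dioxabicyclo[4.1.0]heptan-2-one
Conditions: t-BuOOH (anhydrous, decane), DBU, CH2Cl2, 0 °C → rt
Reagents that add atoms: tert-butyl hydroperoxide CC(C)(C)OO
Why: In this Weitz–Scheffer-type nucleophilic epoxidation the peroxide anion should add to C4 of the half-chair lactone anti to the pseudo-equatorial dienyl group, which sets both oxirane carbons (later C3 and C3a) relative to the existing centre, while the electron-rich diene is inert to the nucleophilic oxidant.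

Step 6
Reactants: 12 (1S,4R,6R)-4-[(2E,4E)-hexa-2,4-dien-2-yl]-6-(propan-2-yl)-3,7-dioxabicyclo[4.1.0]heptan-2-one
Product: 13 1-{(2S,3R)-3-[(2R,3E,5E)-2-hydroxy-3-methylhepta-3,5-dien-1-yl]-3-(propan-2-yl)oxiran-2-yl}ethan-1-one
Conditions: MeLi (1.1 equiv), THF, −78 °C; H2O
Reagents that add atoms: methyllithium [Li]C
Why: Mono-addition of an organolithium to a δ-lactone at low temperature should stop at the lithium hemiketal, which gives the methyl ketone (in equilibrium with its cyclic hemiketal) on work-up.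

Step 7
Reactants: 13 1-{(2S,3R)-3-[(2R,3E,5E)-2-hydroxy-3-methylhepta-3,5-dien-1-yl]-3-(propan-2-yl)oxiran-2-yl}ethan-1-one
Product: 14 1-{(2S,3R)-3-[(2R,3E,5E)-2-[(tert-butyldimethylsilyl)oxy]-3-methylhepta-3,5-dien-1-yl]-3-(propan-2-yl)oxiran-2-yl}ethan-1-one
Conditions: t-BuMe2SiCl, imidazole, DMF, rt
Reagents that add atoms: tert-butyldimethylsilyl chloride CC(C)(C)[Si](C)(C)Cl
Why: Standard silylation of the open-chain secondary alcohol, which also drains the hemiketal equilibrium and protects C1–O until the last step.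

Step 8
Reactants: 14 1-{(2S,3R)-3-[(2R,3E,5E)-2-[(tert-butyldimethylsilyl)oxy]-3-methylhepta-3,5-dien-1-yl]-3-(propan-2-yl)oxiran-2-yl}ethan-1-one
Product: 15 triethyl[(1-{(2S,3R)-3-[(2R,3E,5E)-2-[(tert-butyldimethylsilyl)oxy]-3-methylhepta-3,5-dien-1-yl]-3-(propan-2-yl)oxiran-2-yl}ethenyl)oxy]silane
Conditions: LiN(SiMe3)2, Et3SiCl, Et3N, THF, −78 °C
Reagents that add atoms: chlorotriethylsilane CC[Si](Cl)(CC)CC
Why: Kinetic deprotonation of the methyl group (the oxirane C–H is not enolisable) and O-silylation give the terminal enol silane (silyl enol ether formation).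

Step 9
Reactants: 15 triethyl[(1-{(2S,3R)-3-[(2R,3E,5E)-2-[(tert-butyldimethylsilyl)oxy]-3-methylhepta-3,5-dien-1-yl]-3-(propan-2-yl)oxiran-2-yl}ethenyl)oxy]silane
Product: 16 (1R,3R,3aR,6R,8aR)-1-[(tert-butyldimethylsilyl)oxy]-6,8a-dimethyl-3-(propan-2-yl)-3-[(triethylsilyl)oxy]-2,3,3a,5,6,8a-hexahydroazulen-4(1H)-one
Conditions: Et3SiOSO2CF3 (10 mol%), CH2Cl2, −78 °C; Et3N quench
Reagents that add atoms: none
Why: The silyl triflate silylates the oxirane oxygen, the diene terminus C8a attacks C3a anti to the breaking C–O bond while the enol-silane carbon C5 closes on the diene terminus C6 in a concerted, asynchronous (4+3) cycloaddition of a 2-silyloxyallyl cation equivalent, and the silyl group on the carbonyl oxygen returns to the catalyst pool, leaving C3–O as its triethylsilyl ether. The closest known reaction type is the silyl-triflate-catalysed intramolecular (4+3) cycloaddition of epoxy enol silanes with tethered dienes, which transfers the oxirane chirality. The cyclopentane closes by 5-exo attack of C8a on the oxirane carbon C3a through the C1–C2–C3 link, and the cycloheptene by the second bond of the (4+3) union, C5 onto C6. C3 keeps its oxirane configuration, C3a is set by inversion, C8a by the diene face used in the extended arrangement (E-diene with the tether outside and the methyl inside, cation in its W form), which gives the trans ring fusion, and C6 by the E geometry of the distal alkene (erased in step 10). The step needs ionisation at C3a and not at the tertiary C3 (secured by the enol silane, which stabilises charge only at C3a), the extended over the compact arrangement (expected because the OTES-bearing C4 then turns away from the diene while C1–H lies in the diene plane and the OTBS group on the open face), and seven- over five-membered closure (secured by the s-cis diene).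

Step 10
Reactants: 16 (1R,3R,3aR,6R,8aR)-1-[(tert-butyldimethylsilyl)oxy]-6,8a-dimethyl-3-(propan-2-yl)-3-[(triethylsilyl)oxy]-2,3,3a,5,6,8a-hexahydroazulen-4(1H)-one
Product: 18 (1R,3R,3aR,8aR)-1-[(tert-butyldimethylsilyl)oxy]-6,8a-dimethyl-3-(propan-2-yl)-3-[(triethylsilyl)oxy]-2,3,3a,8a-tetrahydroazulen-4(1H)-one, via trimethylsilyl enol ether 17 (not isolated)
Conditions: LiN(i-Pr)2, THF, −78 °C, then Me3SiCl; Pd(OAc)2 (1.1 equiv), MeCN, rt
Reagents that add atoms: none
Why: Saegusa–Ito dehydrogenation: kinetic enolisation can only occur at C5 (C3a is a hindered methine) and β-hydride elimination can only take the C6 hydrogen, which gives the C5=C6–C7=C8 dienone and erases the C6 centre.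

Step 11
Reactants: 18 (1R,3R,3aR,8aR)-1-[(tert-butyldimethylsilyl)oxy]-6,8a-dimethyl-3-(propan-2-yl)-3-[(triethylsilyl)oxy]-2,3,3a,8a-tetrahydroazulen-4(1H)-one
Product: 19 (1R,3R,3aR,8aR)-1-[(tert-butyldimethylsilyl)oxy]-3-hydroxy-6,8a-dimethyl-3-(propan-2-yl)-2,3,3a,8a-tetrahydroazulen-4(1H)-one
Conditions: HF·pyridine, pyridine, THF, 0 °C
Reagents that add atoms: none
Why: Selective fluoride desilylation: the triethylsilyl ether should cleave much faster than the hindered secondary tert-butyldimethylsilyl ether, unmasking the tertiary hydroxyl that directs step 13.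

Step 12
Reactants: 19 (1R,3R,3aR,8aR)-1-[(tert-butyldimethylsilyl)oxy]-3-hydroxy-6,8a-dimethyl-3-(propan-2-yl)-2,3,3a,8a-tetrahydroazulen-4(1H)-one
Product: 20 (1R,3R,3aR,8aR)-1-[(tert-butyldimethylsilyl)oxy]-3-hydroxy-6,8a-dimethyl-3-(propan-2-yl)-2,3,3a,5,8,8a-hexahydroazulen-4(1H)-one
Conditions: H2 (70 bar), (η6-naphthalene)Cr(CO)3 (20 mol%), THF, 45 °C
Reagents that add atoms: none
Why: Arene–Cr(CO)3-catalysed 1,4-hydrogenation of an s-cis 1,3-diene delivers both hydrogens to the diene termini C5 and C8 within the chromium coordination sphere and should leave the C6=C7 alkene regiospecifically, the s-trans enone unit not being a substrate.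

Step 13
Reactants: 20 (1R,3R,3aR,8aR)-1-[(tert-butyldimethylsilyl)oxy]-3-hydroxy-6,8a-dimethyl-3-(propan-2-yl)-2,3,3a,5,8,8a-hexahydroazulen-4(1H)-one
Product: 21 (1R,3R,3aS,4S,8aR)-1-[(tert-butyldimethylsilyl)oxy]-6,8a-dimethyl-3-(propan-2-yl)-1,2,3,3a,4,5,8,8a-octahydroazulene-3,4-diol
Conditions: Me4NBH(OAc)3, MeCN/AcOH, −30 °C
Reagents that add atoms: none
Why: Evans–Saksena hydroxyl-directed reduction: the alkoxyborohydride formed at C3–O delivers hydride intramolecularly to the ketone face on which the C3 oxygen lies (the face of the angular methyl, which an external hydride would avoid), giving the 1,3-anti diol with the 4S carbinol.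

Step 14
Reactants: 21 (1R,3R,3aS,4S,8aR)-1-[(tert-butyldimethylsilyl)oxy]-6,8a-dimethyl-3-(propan-2-yl)-1,2,3,3a,4,5,8,8a-octahydroazulene-3,4-diol; 22 4-[(tert-butyldimethylsilyl)oxy]benzoic acid
Product: 23 (1R,3R,3aS,4S,8aR)-1-[(tert-butyldimethylsilyl)oxy]-3-hydroxy-6,8a-dimethyl-3-(propan-2-yl)-1,2,3,3a,4,5,8,8a-octahydroazulen-4-yl 4-[(tert-butyldimethylsilyl)oxy]benzoate
Conditions: DCC, DMAP (cat.), CH2Cl2, 0 °C → rt
Reagents that add atoms: none
Why: Steglich esterification should acylate only the secondary C4 hydroxyl, the tertiary C3 hydroxyl being unreactive, with retention at C4.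

Step 15
Reactants: 23 (1R,3R,3aS,4S,8aR)-1-[(tert-butyldimethylsilyl)oxy]-3-hydroxy-6,8a-dimethyl-3-(propan-2-yl)-1,2,3,3a,4,5,8,8a-octahydroazulen-4-yl 4-[(tert-butyldimethylsilyl)oxy]benzoate
Product: 24 (1R,3R,3aS,4S,8aR)-1,3-dihydroxy-6,8a-dimethyl-3-(propan-2-yl)-1,2,3,3a,4,5,8,8a-octahydroazulen-4-yl 4-hydroxybenzoate
Conditions: HF·pyridine, THF, 0 °C → rt
Reagents that add atoms: none
Why: Fluoride desilylation of the aryl and the alkyl silyl ether under mildly acidic conditions should leave the benzoate, the tertiary alcohol and the trisubstituted alkene untouched.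

## Compound list

1 | (E)-but-2-enal | C/C=C/C=O | starting material
2 | 2-(triphenyl-λ5-phosphanylidene)propanal | CC(C=O)=P(c1ccccc1)(c1ccccc1)c1ccccc1 | starting material
3 | (2E,4E)-2-methylhexa-2,4-dienal | C/C=C/C=C(\C)C=O | intermediate
4 | 4,4,5,5-tetramethyl-2-(propa-1,2-dien-1-yl)-1,3,2-dioxaborolane (allenylboronic acid pinacol ester) | C=C=CB1OC(C)(C)C(C)(C)O1 | starting material
5 | 2-{[(4R,5E,7E)-5-methylnona-5,7-dien-1-yn-4-yl]oxy}-4,4,5,5-tetramethyl-1,3,2-dioxaborolane | C/C=C/C=C(\C)[C@H](OB1OC(C)(C)C(C)(C)O1)CC#C | intermediate (not isolated)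
6 | (4R,5E,7E)-5-methylnona-5,7-dien-1-yn-4-ol | C/C=C/C=C(\C)[C@H](O)CC#C | intermediate
7 | trimethyl{[(4R,5E,7E)-5-methylnona-5,7-dien-1-yn-4-yl]oxy}silane | C/C=C/C=C(\C)[C@H](O[Si](C)(C)C)CC#C | intermediate (not isolated)
8 | methyl (5R,6E,8E)-6-methyl-5-[(trimethylsilyl)oxy]deca-6,8-dien-2-ynoate | C/C=C/C=C(\C)[C@H](O[Si](C)(C)C)CC#CC(=O)OC | intermediate (not isolated)
9 | methyl (5R,6E,8E)-5-hydroxy-6-methyldeca-6,8-dien-2-ynoate | C/C=C/C=C(\C)[C@H](O)CC#CC(=O)OC | intermediate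
10 | methyl (2E,5R,6E,8E)-5-hydroxy-6-methyl-3-(propan-2-yl)deca-2,6,8-trienoate | C/C=C/C=C(\C)[C@H](O)C/C(C(C)C)=C\C(=O)OC | intermediate (not isolated)
11 | (6R)-6-[(2E,4E)-hexa-2,4-dien-2-yl]-4-(propan-2-yl)-5,6-dihydro-2H-pyran-2-one | C/C=C/C=C(\C)[C@H]1CC(C(C)C)=CC(=O)O1 | intermediate
12 | (1S,4R,6R)-4-[(2E,4E)-hexa-2,4-dien-2-yl]-6-(propan-2-yl)-3,7-dioxabicyclo[4.1.0]heptan-2-one | C/C=C/C=C(\C)[C@H]1C[C@]2(C(C)C)O[C@@H]2C(=O)O1 | intermediate
13 | 1-{(2S,3R)-3-[(2R,3E,5E)-2-hydroxy-3-methylhepta-3,5-dien-1-yl]-3-(propan-2-yl)oxiran-2-yl}ethan-1-one | C/C=C/C=C(\C)[C@H](O)C[C@]1(C(C)C)O[C@@H]1C(C)=O | intermediate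
14 | 1-{(2S,3R)-3-[(2R,3E,5E)-2-[(tert-butyldimethylsilyl)oxy]-3-methylhepta-3,5-dien-1-yl]-3-(propan-2-yl)oxiran-2-yl}ethan-1-one | C/C=C/C=C(\C)[C@H](O[Si](C)(C)C(C)(C)C)C[C@]1(C(C)C)O[C@@H]1C(C)=O | intermediate
15 | triethyl[(1-{(2S,3R)-3-[(2R,3E,5E)-2-[(tert-butyldimethylsilyl)oxy]-3-methylhepta-3,5-dien-1-yl]-3-(propan-2-yl)oxiran-2-yl}ethenyl)oxy]silane | C/C=C/C=C(\C)[C@H](O[Si](C)(C)C(C)(C)C)C[C@]1(C(C)C)O[C@@H]1C(=C)O[Si](CC)(CC)CC | intermediate
16 | (1R,3R,3aR,6R,8aR)-1-[(tert-butyldimethylsilyl)oxy]-6,8a-dimethyl-3-(propan-2-yl)-3-[(triethylsilyl)oxy]-2,3,3a,5,6,8a-hexahydroazulen-4(1H)-one (trans-fused) | C[C@H]1C=C[C@@]2(C)[C@H](O[Si](C)(C)C(C)(C)C)C[C@@](O[Si](CC)(CC)CC)(C(C)C)[C@@H]2C(=O)C1 | intermediate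
17 | 4-O-trimethylsilyl enol ether (C4=C5) of 16 | C[C@H]1C=C[C@@]2(C)[C@H](O[Si](C)(C)C(C)(C)C)C[C@@](O[Si](CC)(CC)CC)(C(C)C)[C@@H]2C(O[Si](C)(C)C)=C1 | intermediate (not isolated)
18 | (1R,3R,3aR,8aR)-1-[(tert-butyldimethylsilyl)oxy]-6,8a-dimethyl-3-(propan-2-yl)-3-[(triethylsilyl)oxy]-2,3,3a,8a-tetrahydroazulen-4(1H)-one | CC=1C=C[C@@]2(C)[C@H](O[Si](C)(C)C(C)(C)C)C[C@@](O[Si](CC)(CC)CC)(C(C)C)[C@@H]2C(=O)C=1 | intermediate
19 | (1R,3R,3aR,8aR)-1-[(tert-butyldimethylsilyl)oxy]-3-hydroxy-6,8a-dimethyl-3-(propan-2-yl)-2,3,3a,8a-tetrahydroazulen-4(1H)-one | CC=1C=C[C@@]2(C)[C@H](O[Si](C)(C)C(C)(C)C)C[C@@](O)(C(C)C)[C@@H]2C(=O)C=1 | intermediate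
20 | (1R,3R,3aR,8aR)-1-[(tert-butyldimethylsilyl)oxy]-3-hydroxy-6,8a-dimethyl-3-(propan-2-yl)-2,3,3a,5,8,8a-hexahydroazulen-4(1H)-one | CC1=CC[C@@]2(C)[C@H](O[Si](C)(C)C(C)(C)C)C[C@@](O)(C(C)C)[C@@H]2C(=O)C1 | intermediate
21 | (1R,3R,3aS,4S,8aR)-1-[(tert-butyldimethylsilyl)oxy]-6,8a-dimethyl-3-(propan-2-yl)-1,2,3,3a,4,5,8,8a-octahydroazulene-3,4-diol | CC1=CC[C@@]2(C)[C@H](O[Si](C)(C)C(C)(C)C)C[C@@](O)(C(C)C)[C@@H]2[C@@H](O)C1 | intermediate
22 | 4-[(tert-butyldimethylsilyl)oxy]benzoic acid | CC(C)(C)[Si](C)(C)Oc1ccc(cc1)C(O)=O | starting material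
23 | (1R,3R,3aS,4S,8aR)-1-[(tert-butyldimethylsilyl)oxy]-3-hydroxy-6,8a-dimethyl-3-(propan-2-yl)-1,2,3,3a,4,5,8,8a-octahydroazulen-4-yl 4-[(tert-butyldimethylsilyl)oxy]benzoate | CC1=CC[C@@]2(C)[C@H](O[Si](C)(C)C(C)(C)C)C[C@@](O)(C(C)C)[C@@H]2[C@@H](OC(=O)c2ccc(O[Si](C)(C)C(C)(C)C)cc2)C1 | intermediate
24 | (1R,3R,3aS,4S,8aR)-1,3-dihydroxy-6,8a-dimethyl-3-(propan-2-yl)-1,2,3,3a,4,5,8,8a-octahydroazulen-4-yl 4-hydroxybenzoate | CC1=CC[C@@]2(C)[C@H](O)C[C@@](O)(C(C)C)[C@@H]2[C@@H](OC(=O)c2ccc(O)cc2)C1 | target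

## Step count and risks

Total step count: 15. Longest linear sequence: 15 steps (from 1 and 2 to 24).

Steps most likely to fail:

1. Step 9. The diene may add through the compact instead of the extended arrangement (wrong diene face, cis-fused C8a epimer). The silylated oxirane may also ionise at the tertiary C3 with a 1,2-shift, or the enol silane may close on C8 to a five-membered ring. Fallback, setting out from 14 and coming back at 16: the oxyallyl cation is generated free, by base, from an α-bromo ketone. MgBr2·OEt2 in Et2O at −20 °C should open the oxirane of 14 at the carbon next to the ketone with inversion to give the bromohydrin (3R,4R,6R,7E,9E)-3-bromo-6-[(tert-butyldimethylsilyl)oxy]-4-hydroxy-7-methyl-4-(propan-2-yl)undeca-7,9-dien-2-one F1. Silylation with Et3SiOSO2CF3 and 2,6-lutidine gives its 4-O-triethylsilyl ether (3R,4R,6R,7E,9E)-3-bromo-6-[(tert-butyldimethylsilyl)oxy]-7-methyl-4-(propan-2-yl)-4-[(triethylsilyl)oxy]undeca-7,9-dien-2-one F2. Et3N in CF3CH2OH (or LiClO4/Et3N in Et2O) then ionises F2 to the 2-oxyallyl cation, which undergoes the classical intramolecular (4+3) cycloaddition to 16. In this mode C3a is set by the preference of the isopropyl group on C3 to lie next to the C3a hydrogen, not by inversion.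

2. Step 12. Hydrogen transfer to the hindered diene may be slow, and the β,γ-alkene may drift into conjugation with the ketone. Fallback, setting out from 18 and coming back at 20: dissolving-metal reduction of the dienone (Li, liquid NH3/THF, −78 °C) adds hydrogen at C8 and gives the dienolate, which solid NH4Cl protonates kinetically at C5. This should give the deconjugated ketone (1R,3R,3aR,8aR)-1-[(tert-butyldimethylsilyl)oxy]-6,8a-dimethyl-3-(propan-2-yl)-3-[(triethylsilyl)oxy]-2,3,3a,5,8,8a-hexahydroazulen-4(1H)-one F3. HF·pyridine in THF/pyridine then removes the triethylsilyl group to give 20.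

3. Step 5. Peroxide addition at the fully substituted β-carbon may be slow, the peroxide anion may open the lactone, or the anti selectivity may be insufficient. Fallback, setting out from 9 and coming back at 14, with reagent-controlled epoxidation of an allylic alcohol in place of substrate control:
   - t-BuMe2SiCl/imidazole gives methyl (5R,6E,8E)-5-[(tert-butyldimethylsilyl)oxy]-6-methyldeca-6,8-dien-2-ynoate F4.
   - The same copper-catalysed i-PrMgCl addition, now without lactonisation, gives methyl (2E,5R,6E,8E)-5-[(tert-butyldimethylsilyl)oxy]-6-methyl-3-(propan-2-yl)deca-2,6,8-trienoate F5.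
   - DIBAL-H (CH2Cl2, −78 °C) gives (2E,5R,6E,8E)-5-[(tert-butyldimethylsilyl)oxy]-6-methyl-3-(propan-2-yl)deca-2,6,8-trien-1-ol F6.
   - Sharpless epoxidation (Ti(OiPr)4, D-(−)-diethyl tartrate, t-BuOOH, 4 Å MS, CH2Cl2, −20 °C) gives {(2R,3R)-3-[(2R,3E,5E)-2-[(tert-butyldimethylsilyl)oxy]-3-methylhepta-3,5-dien-1-yl]-3-(propan-2-yl)oxiran-2-yl}methanol F7.
   - Dess–Martin periodinane gives (2S,3R)-3-[(2R,3E,5E)-2-[(tert-butyldimethylsilyl)oxy]-3-methylhepta-3,5-dien-1-yl]-3-(propan-2-yl)oxirane-2-carbaldehyde F8.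
   - MeMgBr gives 1-{(2R,3R)-3-[(2R,3E,5E)-2-[(tert-butyldimethylsilyl)oxy]-3-methylhepta-3,5-dien-1-yl]-3-(propan-2-yl)oxiran-2-yl}ethan-1-ol F9 (both carbinol epimers).
   - A second Dess–Martin oxidation converges both epimers on 14.

Further compounds
F1 | step 9 | (3R,4R,6R,7E,9E)-3-bromo-6-[(tert-butyldimethylsilyl)oxy]-4-hydroxy-7-methyl-4-(propan-2-yl)undeca-7,9-dien-2-one | C/C=C/C=C(\C)[C@H](O[Si](C)(C)C(C)(C)C)C[C@@](O)(C(C)C)[C@@H](Br)C(C)=O
F2 | step 9 | (3R,4R,6R,7E,9E)-3-bromo-6-[(tert-butyldimethylsilyl)oxy]-7-methyl-4-(propan-2-yl)-4-[(triethylsilyl)oxy]undeca-7,9-dien-2-one | C/C=C/C=C(\C)[C@H](O[Si](C)(C)C(C)(C)C)C[C@@](O[Si](CC)(CC)CC)(C(C)C)[C@@H](Br)C(C)=O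
F3 | step 12 | (1R,3R,3aR,8aR)-1-[(tert-butyldimethylsilyl)oxy]-6,8a-dimethyl-3-(propan-2-yl)-3-[(triethylsilyl)oxy]-2,3,3a,5,8,8a-hexahydroazulen-4(1H)-one | CC1=CC[C@@]2(C)[C@H](O[Si](C)(C)C(C)(C)C)C[C@@](O[Si](CC)(CC)CC)(C(C)C)[C@@H]2C(=O)C1
F4 | step 5 | methyl (5R,6E,8E)-5-[(tert-butyldimethylsilyl)oxy]-6-methyldeca-6,8-dien-2-ynoate | C/C=C/C=C(\C)[C@H](O[Si](C)(C)C(C)(C)C)CC#CC(=O)OC
F5 | step 5 | methyl (2E,5R,6E,8E)-5-[(tert-butyldimethylsilyl)oxy]-6-methyl-3-(propan-2-yl)deca-2,6,8-trienoate | C/C=C/C=C(\C)[C@H](O[Si](C)(C)C(C)(C)C)C/C(C(C)C)=C\C(=O)OC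
F6 | step 5 | (2E,5R,6E,8E)-5-[(tert-butyldimethylsilyl)oxy]-6-methyl-3-(propan-2-yl)deca-2,6,8-trien-1-ol | C/C=C/C=C(\C)[C@H](O[Si](C)(C)C(C)(C)C)C/C(C(C)C)=C\CO
F7 | step 5 | {(2R,3R)-3-[(2R,3E,5E)-2-[(tert-butyldimethylsilyl)oxy]-3-methylhepta-3,5-dien-1-yl]-3-(propan-2-yl)oxiran-2-yl}methanol | C/C=C/C=C(\C)[C@H](O[Si](C)(C)C(C)(C)C)C[C@]1(C(C)C)O[C@@H]1CO
F8 | step 5 | (2S,3R)-3-[(2R,3E,5E)-2-[(tert-butyldimethylsilyl)oxy]-3-methylhepta-3,5-dien-1-yl]-3-(propan-2-yl)oxirane-2-carbaldehyde | C/C=C/C=C(\C)[C@H](O[Si](C)(C)C(C)(C)C)C[C@]1(C(C)C)O[C@@H]1C=O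
F9 | step 5 | 1-{(2R,3R)-3-[(2R,3E,5E)-2-[(tert-butyldimethylsilyl)oxy]-3-methylhepta-3,5-dien-1-yl]-3-(propan-2-yl)oxiran-2-yl}ethan-1-ol (both carbinol epimers) | C/C=C/C=C(\C)[C@H](O[Si](C)(C)C(C)(C)C)C[C@]1(C(C)C)O[C@@H]1C(C)O
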